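**Plan**

1. Retrosynthetic cuts, in order: the allyl–O bond on ring B; the C1–C2 bond of ring A, with C2 handed back to the oxygen on C6 so that ring A becomes a 2-pyrone; the CH2–C(=O)Ar bond of the side arm; the two ring–prenyl C–C bonds.
2. Enabling feature: ring A has oxygen on C2, C4 and C6 with only O4 methylated, prenyl on C3 and C5, and the aroyl group on C1. It is a folded tetraketide whose carbons C2–C6 match C2–C6 of a 4-methoxy-3,5-diprenyl-2-pyrone, and whose C1 is the CH2 of an aroylmethyl arm on pyrone C6.
3. Forward: the purchased pyrone is dibrominated and diprenylated, and its C6 methyl is acylated with the ring-B ester (ring B bought intact). The pyrone ring is then opened and ring A closed by C-acylation, and deallylation finishes the synthesis.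
4. Stereochemistry: the target has no stereocentre and no stereogenic double bond. The one geometric requirement, ester and ketone arm cis across the enol ether of the opened intermediate, is inherited from the pyrone ring.

Key step: step 5

Remark: the ring-B phenol is carried as an allyl ether, not an acetal, so that its release needs no acid next to the two ortho-prenyl phenols of ring A.

**Route**

Step 1
Reactants: 1 4-methoxy-6-methyl-2H-pyran-2-one
Product: 3 3,5-dibromo-4-methoxy-6-methyl-2H-pyran-2-one, via 3-bromo-4-methoxy-6-methyl-2H-pyran-2-one 2 (not isolated)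
Conditions: NBS (2.3 equiv), MeCN, 25 → 60 °C, dark
Reagents that add atoms: N-bromosuccinimide, O=C1CCC(=O)N1Br
Why: Ionic electrophilic bromination should take C3 (beta carbon of the 4-methoxy enol ether) first and then C5 (beta to the ring oxygen), the only two ring C–H positions, while the polar solvent and exclusion of light avoid a radical chain at the C6 methyl.

Step 2
Reactants: 3 3,5-dibromo-4-methoxy-6-methyl-2H-pyran-2-one; 4 tributyl(3-methylbut-2-enyl)stannane (2.6 equiv)
Product: 6 4-methoxy-6-methyl-3,5-bis(3-methylbut-2-enyl)-2H-pyran-2-one, via 5-bromo-4-methoxy-6-methyl-3-(3-methylbut-2-enyl)-2H-pyran-2-one 5 (not isolated)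
Conditions: Pd(PPh3)4 (10 mol %), DMF (degassed), 95 °C
Reagents that add atoms: none
Why: In this twofold Migita–Kosugi–Stille coupling zerovalent palladium should insert into the electron-poorer C3–Br bond and then into C5–Br, and with PPh3 as ligand the allylpalladium intermediate can equilibrate to its primary form before reductive elimination, so the linear 3-methylbut-2-enyl group is expected at both carbons.

Step 3
Reactants: 7 methyl 3-hydroxybenzoate
Product: 8 methyl 3-(prop-2-enyloxy)benzoate
Conditions: 3-bromoprop-1-ene (1.2 equiv), K2CO3 (1.5 equiv), acetone, reflux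
Reagents that add atoms: 3-bromoprop-1-ene, C=CCBr
Why: In this Williamson ether synthesis the phenoxide formed with K2CO3 displaces bromide from the allylic halide by SN2, and the methyl ester is untouched under anhydrous, weakly basic conditions.

Step 4
Reactants: 6 4-methoxy-6-methyl-3,5-bis(3-methylbut-2-enyl)-2H-pyran-2-one; 8 methyl 3-(prop-2-enyloxy)benzoate (1.1 equiv)
Product: 9 4-methoxy-3,5-bis(3-methylbut-2-enyl)-6-{2-oxo-2-[3-(prop-2-enyloxy)phenyl]ethyl}-2H-pyran-2-one
Conditions: LiN(i-Pr)2 (2.2 equiv), THF, −78 °C; then 8, −78 → −30 °C; AcOH quench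
Reagents that add atoms: none
Why: Lateral (vinylogous) deprotonation of the C6 methyl gives a lithium trienolate that should undergo crossed Claisen acylation at its exocyclic carbon with the non-enolisable ester, C3 and C5 being blocked, the second equivalent of base holding the acidic aroylmethyl product as its enolate against proton quench and double addition, and the allyl aryl ether being inert to the amide base at −78 °C.

Step 5
Reactants: 9 4-methoxy-3,5-bis(3-methylbut-2-enyl)-6-{2-oxo-2-[3-(prop-2-enyloxy)phenyl]ethyl}-2H-pyran-2-one
Product: 11 [2,6-dihydroxy-4-methoxy-3,5-bis(3-methylbut-2-enyl)phenyl][3-(prop-2-enyloxy)phenyl]methanone, via ring-opened methyl ester 10 (not isolated)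
Conditions: Mg(OMe)2 (5 equiv, commercial solution in MeOH), MeOH, reflux; then 1 M HCl, 0 °C
Reagents that add atoms: none
Why: Methoxide adds to the lactone carbonyl (pyrone C2) and the ring opens to methyl ester 10, in which the former C5=C6–O unit is a ketone and the aroylmethyl CH2 is the central carbon of a magnesium-chelated 1,3-diketone enolate. That carbanion (future C1) attacks the ester carbon (future C2) in a Claisen (Dieckmann-type) condensation, a 6-(enolexo)-exo-trig closure that forms the C1–C2 bond and ring A; loss of methoxide and enolisation then give the arene, so 9 is isomerised to 11, driven by aromatisation and by two hydrogen bonds from the new 2- and 6-hydroxyls to the ketone. The closest known reaction is the Mg(OMe)2-induced recyclisation of 6-acylmethyl-4-methoxy-2-pyrones and of 3,5,7-triketo esters to acylphloroglucinols, used here on a pyrone with two extra alkyl groups. No stereocentre is created, since the transient C4 stereocentre of 10 is lost on enolisation. The step needs Claisen folding to win over aldol folding and over retro-Claisen cleavage of the diketone: the retained enol ether keeps the ester alpha-carbon sp2, fully substituted and non-nucleophilic, its ring-derived geometry holds ester and carbanion cis, and magnesium chelation shields the diketone from methoxide. Methoxide in methanol makes any exchange at the ester or at C4 degenerate, the basic medium keeps the prenyl alkenes from adding to the neighbouring phenols, and the allyl ether is inert.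

Step 6
Reactants: 11 [2,6-dihydroxy-4-methoxy-3,5-bis(3-methylbut-2-enyl)phenyl][3-(prop-2-enyloxy)phenyl]methanone
Product: 12 [2,6-dihydroxy-4-methoxy-3,5-bis(3-methylbut-2-enyl)phenyl](3-hydroxyphenyl)methanone
Conditions: Pd(PPh3)4 (5 mol %), morpholine (10 equiv), THF, 25 °C; dilute citric acid wash
Reagents that add atoms: none
Why: In this Tsuji–Trost-type deallylation zerovalent palladium ionises the aryl allyl ether to a pi-allylpalladium complex and the phenoxide, and excess morpholine traps the allyl group, so the phenol is freed without acid and neither the prenyl alkenes (no leaving group) nor the ortho-prenyl phenols (no chroman closure) should react.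

**Compound list**

1 | 4-methoxy-6-methyl-2H-pyran-2-one | COc1cc(C)oc(=O)c1 | starting material
2 | 3-bromo-4-methoxy-6-methyl-2H-pyran-2-one | COc1cc(C)oc(=O)c1Br | intermediate (not isolated)
3 | 3,5-dibromo-4-methoxy-6-methyl-2H-pyran-2-one | COc1c(Br)c(C)oc(=O)c1Br | intermediate
4 | tributyl(3-methylbut-2-enyl)stannane | CCCC[Sn](CCCC)(CCCC)CC=C(C)C | starting material
5 | 5-bromo-4-methoxy-6-methyl-3-(3-methylbut-2-enyl)-2H-pyran-2-one | COc1c(Br)c(C)oc(=O)c1CC=C(C)C | intermediate (not isolated)
6 | 4-methoxy-6-methyl-3,5-bis(3-methylbut-2-enyl)-2H-pyran-2-one | COc1c(CC=C(C)C)c(C)oc(=O)c1CC=C(C)C | intermediate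
7 | methyl 3-hydroxybenzoate | COC(=O)c1cccc(O)c1 | starting material
8 | methyl 3-(prop-2-enyloxy)benzoate | COC(=O)c1cccc(OCC=C)c1 | intermediate
9 | 4-methoxy-3,5-bis(3-methylbut-2-enyl)-6-{2-oxo-2-[3-(prop-2-enyloxy)phenyl]ethyl}-2H-pyran-2-one | COc1c(CC=C(C)C)c(=O)oc(CC(=O)c2cccc(OCC=C)c2)c1CC=C(C)C | intermediate
10 | methyl (2E)-3-methoxy-2,4-bis(3-methylbut-2-enyl)-5,7-dioxo-7-[3-(prop-2-enyloxy)phenyl]hept-2-enoate (racemic at C4, present as its magnesium enolate) | COC(=O)/C(CC=C(C)C)=C(OC)\C(CC=C(C)C)C(=O)CC(=O)c1cccc(OCC=C)c1 | intermediate (not isolated)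
11 | [2,6-dihydroxy-4-methoxy-3,5-bis(3-methylbut-2-enyl)phenyl][3-(prop-2-enyloxy)phenyl]methanone | COc1c(CC=C(C)C)c(O)c(C(=O)c2cccc(OCC=C)c2)c(O)c1CC=C(C)C | intermediate
12 | [2,6-dihydroxy-4-methoxy-3,5-bis(3-methylbut-2-enyl)phenyl](3-hydroxyphenyl)methanone | COc1c(CC=C(C)C)c(O)c(C(=O)c2cccc(O)c2)c(O)c1CC=C(C)C | target

**Count and risks**

Total steps: 6. Longest linear sequence: 5 steps (steps 1, 2, 4, 5, 6; 1 → 3 → 6 → 9 → 11 → 12).

Step 5 (ring opening and Claisen closure). With alkyl groups on both sides, methoxide attack on the lactone carbonyl and C-acylation at the hindered tetrasubstituted ester may be slow. Re-lactonisation or methoxide cleavage of the aroyl diketone could then consume the material. The fallback keeps the ring transformation but runs it on the unhindered parent system and adds the prenyl groups afterwards. It sets out from 1 and returns to the route at 11. Compound 1 is deprotonated at its C6 methyl with LiN(i-Pr)2 in THF at −78 °C and acylated with 8 to give 4-methoxy-6-{2-oxo-2-[3-(prop-2-enyloxy)phenyl]ethyl}-2H-pyran-2-one F1. Mg(OMe)2 in refluxing methanol should convert F1, through the opened ester methyl (2E)-3-methoxy-5,7-dioxo-7-[3-(prop-2-enyloxy)phenyl]hept-2-enoate F2, into (2,6-dihydroxy-4-methoxyphenyl)[3-(prop-2-enyloxy)phenyl]methanone F3. The two free ring-A carbons of F3 are then C-prenylated with 1-bromo-3-methylbut-2-ene and DBU in THF to give 11. This late prenylation is less selective (O-alkylation and over-alkylation compete), which is why it is not the main route.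

Step 2 (double prenyl coupling). Oxidative addition at the hindered, more electron-rich C5–Br bond may stall after the first coupling. Reductive elimination through the tertiary allyl terminus would attach the group as 1,1-dimethylallyl. The fallback sets out from 3 and returns at 6. Twofold Stille coupling of 3 with allyltributylstannane (Pd(PPh3)4, DMF, 95 °C) has no regiochemical ambiguity and a faster transmetalation, and should give 4-methoxy-6-methyl-3,5-di(prop-2-enyl)-2H-pyran-2-one F4. Double olefin cross-metathesis of F4 with excess 2-methylbut-2-ene (second-generation Grubbs catalyst, CH2Cl2, 40 °C) then converts both allyl groups into prenyl groups and gives 6.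

Step 4 (acylation of the lateral anion). Proton transfer from the acidic product to unreacted trienolate may stop the reaction at partial conversion, and the trienolate may add to the lactone of a second pyrone. The fallback changes the oxidation level of the electrophile; it sets out from 8 and returns at 9. Ester 8 is reduced with i-Bu2AlH (CH2Cl2, −78 → 0 °C) to [3-(prop-2-enyloxy)phenyl]methanol F5, which MnO2 in CH2Cl2 oxidises to 3-(prop-2-enyloxy)benzaldehyde F6. Aldol addition of lithiated 6 (LiN(i-Pr)2, 1.1 equiv, THF, −78 °C) to F6 gives racemic 6-{2-hydroxy-2-[3-(prop-2-enyloxy)phenyl]ethyl}-4-methoxy-3,5-bis(3-methylbut-2-enyl)-2H-pyran-2-one F7. This adduct is not acidic enough to quench the nucleophile. Buffered Dess–Martin oxidation (NaHCO3, CH2Cl2, 0 °C) then gives 9 without dehydration to the styrylpyrone.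

**Further compounds**

F1 | step 5 | 4-methoxy-6-{2-oxo-2-[3-(prop-2-enyloxy)phenyl]ethyl}-2H-pyran-2-one | COc1cc(CC(=O)c2cccc(OCC=C)c2)oc(=O)c1
F2 | step 5 | methyl (2E)-3-methoxy-5,7-dioxo-7-[3-(prop-2-enyloxy)phenyl]hept-2-enoate | COC(=O)/C=C(OC)\CC(=O)CC(=O)c1cccc(OCC=C)c1
F3 | step 5 | (2,6-dihydroxy-4-methoxyphenyl)[3-(prop-2-enyloxy)phenyl]methanone | COc1cc(O)c(C(=O)c2cccc(OCC=C)c2)c(O)c1
F4 | step 2 | 4-methoxy-6-methyl-3,5-di(prop-2-enyl)-2H-pyran-2-one | COc1c(CC=C)c(C)oc(=O)c1CC=C
F5 | step 4 | [3-(prop-2-enyloxy)phenyl]methanol | OCc1cccc(OCC=C)c1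
F6 | step 4 | 3-(prop-2-enyloxy)benzaldehyde | O=Cc1cccc(OCC=C)c1
F7 | step 4 | 6-{2-hydroxy-2-[3-(prop-2-enyloxy)phenyl]ethyl}-4-methoxy-3,5-bis(3-methylbut-2-enyl)-2H-pyran-2-one (racemic) | COc1c(CC=C(C)C)c(=O)oc(CC(O)c2cccc(OCC=C)c2)c1CC=C(C)C
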